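The earlier runs and the new flask were computed with made-up constants; noise was put on by code.

Grey and amber held the same substrate and catalyst, yet at 3.00 d grey stood at 81.0 % of target, higher than amber's 21.5 %, so I looked for what stops a flask and what paces it.

common to all: substrate 18 mM; free catalyst 0.11 mM
- amber: coupling partner 3.9 mM; run made earlier
- ochre: coupling partner 9.7 mM; run made earlier
- grey: coupling partner 21 mM; run made earlier
- cedar: coupling partner 18.9 mM; time 3.0 d
- elm: coupling partner 10.0 mM; time 3.0 d
- birch: coupling partner 12.0 mM; time 3.0 d
- oak: coupling partner 5.00 mM; time 3.0 d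

| run | time / d | target / % | substrate / % |
|---|---|---|---|
| amber | 0.250 | 6.6 | 93.8 |
| amber | 0.417 | 10.0 | 90.5 |
| amber | 0.833 | 17.4 | 82.9 |
| amber | 1.67 | 21.2 | 78.5 |
| amber | 3.00 | 21.5 | 79.0 |
| ochre | 0.250 | 7.3 | 91.5 |
| ochre | 0.833 | 26.5 | 73.7 |
| ochre | 1.25 | 36.9 | 63.9 |
| ochre | 2.00 | 49.9 | 50.4 |
| ochre | 3.00 | 51.9 | 47.3 |
| grey | 0.250 | 9.2 | 90.8 |
| grey | 0.417 | 13.9 | 85.9 |
| grey | 0.833 | 29.1 | 71.7 |
| grey | 1.67 | 54.7 | 44.6 |
| grey | 3.00 | 81.0 | 15.9 |

(each reading ± 0.5 percentage points)



* all flasks from highest to lowest amount of target, in percent of the substrate charged, at 3.0 d (cedar / elm / birch / oak)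
* the amount of target, in percent of the substrate charged of the flask you put first, at 3.0 d
* the amount of target, in percent of the substrate charged of the flask you put last, at 3.0 d

I took the stop first. Amber's plateau matched its partner charge as a share of substrate, 21.7 %, and ochre's 51.9 % lay just under its 53.9 %, so I read the coupling as one to one, with partner the limiting reagent. That put the ceilings at 27.8 % for oak, 55.6 % for elm and 66.7 % for birch. Cedar's partner charge of 18.9 mM stood above its substrate charge of 18 mM, so on a one-to-one coupling cedar's ceiling was the whole substrate charge.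

Then I took the pace. Grey's reading at 1.67 d gave 53.6 d⁻¹, the turnover frequency, meaning target made per catalyst charged per day. Ochre, with about half of grey's partner, read 52.1 d⁻¹ at 0.833 d, so I let the pace stand apart from partner. At that pace I reckoned birch at its ceiling in 2.04 d, sooner than 3.0 d, and elm and oak had lower ceilings still. I trimmed all three by ochre's plateau over its ceiling, 96.3 %, which gave birch 64.2 %, elm 53.5 % and oak 26.8 %.

Cedar came out at 98.3 % on the first pass, under its ceiling. The weak link was the steady pace, since grey's whole-run figure had fallen to 44.2 d⁻¹. Going round again with that figure, I committed to 81.0 % for cedar, which is simply grey's reading carried over.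

The forecast gave cedar > birch > elm > oak, with 76 % first and 27.3 % last: “Cedar has slightly less partner than grey, so it is rate-limited and slightly slower”. Its order matched mine, but its cedar stood lower.

The flask gave cedar > birch > elm > oak, with cedar at 80.8 %, birch at 63.6 %, elm at 53.6 % and oak at 27.3 %.

    coupling partner + free catalyst → catalyst intermediate A (k = 1800 L mol⁻¹ h⁻¹)
    catalyst intermediate A → by-product + catalyst intermediate B (k = 9.50 h⁻¹)
    substrate + catalyst intermediate B → catalyst intermediate C (k = 690 L mol⁻¹ h⁻¹)
    catalyst intermediate C → catalyst intermediate D (k = 12.0 h⁻¹)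
    catalyst intermediate D → free catalyst + target (k = 9.30 h⁻¹)
    coupling partner + free catalyst + target → free catalyst + over-reaction product (k = 6600 L² mol⁻² h⁻¹)

Cedar's mean turnover frequency came to 44.0 d⁻¹, lower than grey's early 53.6 d⁻¹. The forecast's order would have failed with cedar under birch's 63.6 %, and a neighbour flask stood there: it was like cedar but held 0.044 mM of free catalyst. Its target stayed inside grey's early range, so I used the early pace, and 53.6 d⁻¹ gave 39.3 %. That neighbour flask gave 39.7 %, with 60 % of its substrate left.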